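Monday's flask at 70 °C levels off about twice as high as Tuesday's at 55 °C, with the same 0.90 equiv of reagent in both. So you need that level, which I call the ceiling, and the pace at which target closes on it.

in all of them: solid substrate 0.38 M

|  | reagent | temperature | remark | time |
|---|---|---|---|---|
| Monday's | 0.90 equiv | 70 °C | the very flask that is asked about, followed so far |  |
| Tuesday's | 0.90 equiv | 55 °C | run made earlier |  |
| flask | 0.900 equiv | 70 °C |  | 4.0 h |

| run | time / min | target / % |
|---|---|---|
| Monday's | 15.0 | 5.1 |
| Monday's | 50.0 | 23.0 |
| Monday's | 80.0 | 36.4 |
| Monday's | 120 | 40.6 |
| Monday's | 180 | 42.6 |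
| Monday's | 240 | 45.1 |
| Tuesday's | 30.0 | 3.2 |
| Tuesday's | 120 | 20.8 |
| Tuesday's | 180 | 23.6 |
| Tuesday's | 240 | 23.5 |
| Tuesday's | 360 | 22.1 |
| Tuesday's | 480 | 23.9 |

(each reading ± 1 percentage point)

- given per volume of solution although it is solid: solid substrate
- target taken out counts as made
- at the start none of the solid substrate is in solution
- additions bring no volume worth counting

- midnight: at 4.0 h add reagent, 100 % of the amount charged, then wait 4.0 h
- spring: at 4.0 h take out 90 % of the target then present, then wait 4.0 h
- dawn: at 4.0 h raise the temperature by 25 K, then wait 4.0 h
- dusk: change nothing and wait 4.0 h more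

1. target, in percent of the solid substrate first charged, at 4.0 h
2. the remedy with the largest gain of target, or "none" below 2 percentage points (midnight / spring / dawn / dusk / none)
3. target present, with what was taken out counted in, in percent of the solid substrate first charged, after midnight
4. target present, with what was taken out counted in, in percent of the solid substrate first charged, after dusk

As a first pass, take the ceiling in Monday's flask as the mean of its last two readings, 43.9 %. The distance below that ceiling shrinks from 7.5 percentage points at 80.0 min to 3.2 points at 120 min, which means it halves every 33.4 min. The weak link is the ceiling, which stands lower than the last reading of 45.1 %. So reforge it: at that pace, a share 0.0830 of the distance at 120 min still remains at 240 min, and this puts the ceiling at 45.5 %. The distances then give the closing half-time, the time in which the distance to the ceiling halves, as in a first-order approach: 44.8 min.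

From the reading at 120 min, I commit to 44.7 % of target at 4.0 h and 45.5 % after dusk, a gain of 0.80 points. Both runs carry 0.90 equiv of reagent, so neither shows what more reagent does, whereas Monday's hotter run reads more target than Tuesday's at 240 min, 45.1 % against 23.5 %. I therefore choose dawn and give no figure for midnight.

The forecast gives 44.5 % (43 % to 46 %) at 4.0 h and 46 % (44 % to 50 %) after dusk. It differs from me on the remedy: it names midnight, with 80 % (62 % to 90 %), holding that “a second reagent charge should push the target strongly”.

The flask gives 44.5 % of target at 4.0 h. Dawn adds 18 points, more than spring's 14 points, midnight's 2.3 points or dusk's 1.8 points. Midnight ends at 46.9 % and dusk at 46.3 %.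

    starting material → intermediate (k = 0.00400 s⁻¹, Ea = 91.0 kJ mol⁻¹)
    reagent + intermediate → target (k = 0.00330 M⁻¹ s⁻¹, Ea = 80.0 kJ mol⁻¹)
    target ⇌ isomer of the product (K = 0.440, k = 0.00120 s⁻¹, Ea = 102 kJ mol⁻¹, ΔH = −75.0 kJ mol⁻¹)
    solid substrate ⇌ starting material, rate k4*(cs4 - [starting material]) while solid is left; crystals form when [starting material] > cs4 (solubility = 0.130 M, k = 0.00120 s⁻¹)
    starting material + target → side product (k = 0.0170 M⁻¹ s⁻¹, Ea = 55.0 kJ mol⁻¹)
    (constants at 70 °C)

In this flask, dusk stands 0.80 points above my reckoning. For the same flask read at 1.5 h, start from the distance of 9.1 points at 80.0 min and shrink it over 10.0 min with the closing half-time of 44.8 min. That gives 37.7 % of target, and that flask holds 36.6 %.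

The readings come from a simulation on assumed constants, noise included.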